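**Retrosynthetic overview**
1. Target 17 is a cis-fused daucane (cyclopentane C1–C5; cycloheptane C1, C5–C10). Late stage: tiglates by acylation, the 8α,9α-epoxide by delivery from the 10α-OH, the 10α-OH by reduction of a C8=C9–C10=O enone, the 6β-OH by delivery from the 4α-OH.
2. Key disconnection: in the seven-membered ring the two acyloxy carbons C6 and C10 stand 1,4 across the ring-fusion bond C1–C5 and are joined on the other side by the symmetric unit C7–C8(CH3)–C9. A cycloheptane-1,4-dione is the retron of a cyclobutane-1,2-diol cleavage, so the C6–C10 bond is re-formed to give a 5-4-5 tricycle.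
3. The tricycle is the [2+2] photoadduct of enone 5 (C1–C5, C1-methyl, C2-OTBS) and the mirror-symmetric bis(silyloxy)cyclopentene 2 (C6–C10, C8-methyl). Isopropyl is added to the C4 ketone before the ring enlargement.
4. Order of rings: cyclopentane (purchased silyloxycyclopentenone), then cyclobutane with its auxiliary cyclopentane (photoaddition), then the seven-membered ring last (step 6), then the epoxide.
5. All stereocentres relay from the purchased centre C2: C1/C5 (photoaddition anti to OTBS), C4 (exo attack), C6 (delivery from O4), C10 (convex face), C8/C9 (delivery from O10). Photoadduct isomers at C6/C10 and the C8 epimers converge.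

Key step: step 6

Remark 1: Daucane numbering is used: C1 (ring-fusion C with CH3), C2, C3, C4 (isopropyl carbon), C5 (ring-fusion CH), C6–C10 (seven-membered ring, C8 bears CH3). β is the face of the C1 methyl; the target SMILES defines a cis ring fusion (5β-H), 2β-OH, 4α-OH, 6β- and 10α-acyloxy and an 8α,9α-epoxide.
Remark 2: The photoadduct is drawn as the cis-anti-cis isomer and C8 is left undefined (epimer mixture) in 6–12; both features are erased later.

Step 1
Reactants: 1 dimethyl 3-methylpentanedioate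
Product: 2 4-methyl-1,2-bis(trimethylsilyloxy)cyclopent-1-ene
Conditions: Na, TMSCl, toluene, reflux
Reagents that add atoms: chlorotrimethylsilane, C[Si](C)(C)Cl
Why: Acyloin condensation with in-situ silylation (Rühlmann variant) closes the five-membered ring of a glutarate and traps the enediolate; the methyl-bearing carbon lies on the mirror plane, so no stereocentre arises.

Step 2
Reactants: 3 (S)-4-(tert-butyldimethylsilyloxy)cyclopent-2-en-1-one
Product: 4 (3S,4S)-4-(tert-butyldimethylsilyloxy)-3-methyl-1-(trimethylsilyloxy)cyclopent-1-ene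
Conditions: Me2CuLi (from MeLi and CuI), TMSCl, THF, −78 °C; Et3N
Reagents that add atoms: lithium dimethylcuprate, [Li+].C[Cu-]C; chlorotrimethylsilane, C[Si](C)(C)Cl
Why: Gilman conjugate addition trans to the silyloxy group with in-situ O-silylation of the enolate, which prevents enolate equilibration and β-elimination of the silyloxy group; the new C3 centre is erased in step 3.

Step 3
Reactants: 4 (3S,4S)-4-(tert-butyldimethylsilyloxy)-3-methyl-1-(trimethylsilyloxy)cyclopent-1-ene
Product: 5 (S)-4-(tert-butyldimethylsilyloxy)-3-methylcyclopent-2-en-1-one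
Conditions: Pd(OAc)2 (10 mol %), O2 (1 atm), DMSO, 23 °C
Reagents that add atoms: none
Why: Saegusa–Ito oxidation (catalytic Pd(II)/O2): the Pd enolate eliminates the only β-hydrogen (H-3) to regenerate the enone with the methyl now on the β-carbon; the silyloxy-bearing stereocentre is not involved.

Step 4
Reactants: 5 (S)-4-(tert-butyldimethylsilyloxy)-3-methylcyclopent-2-en-1-one; 2 4-methyl-1,2-bis(trimethylsilyloxy)cyclopent-1-ene
Product: 6 cis-anti-cis photoadduct 5-(tert-butyldimethylsilyloxy)-6,9-dimethyl-1,7-bis(trimethylsilyloxy)tricyclo[5.3.0.0^{2,6}]decan-3-one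
Conditions: hν (λ > 300 nm, Pyrex), 2 (4 equiv), hexane, −20 °C
Reagents that add atoms: none
Why: Enone–alkene [2+2] photocycloaddition (triplet enone, 1,4-biradical): the alkene adds to the enone face anti to the C2 silyloxy group, which sets the quaternary C1 (CH3 β) and C5 (H β) cis; the symmetric alkene excludes regioisomers, and the C6/C10 (cis-anti or cis-syn) and C8 isomers need no separation because these centres are erased in steps 6 and 10.

Step 5
Reactants: 6 cis-anti-cis photoadduct (tricyclic C4 ketone)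
Product: 7 5-(tert-butyldimethylsilyloxy)-3-isopropyl-6,9-dimethyl-1,7-bis(trimethylsilyloxy)tricyclo[5.3.0.0^{2,6}]decan-3-ol (4β-isopropyl; 4α-OH)
Conditions: i-PrMgCl, LaCl3·2LiCl, THF, −20 → 0 °C
Reagents that add atoms: isopropylmagnesium chloride, CC(C)[Mg]Cl
Why: Lanthanide-promoted Grignard 1,2-addition suppresses enolisation and β-hydride transfer; the nucleophile attacks the exo (β) face of the bicyclo[3.2.0]heptanone unit, anti to the cyclobutane and its endo silyloxy group, which sets C4 as 4β-isopropyl/4α-OH.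

Step 6
Reactants: 7 tricyclic tertiary alcohol (bis-TMS ether)
Product: 9 2β-(tert-butyldimethylsilyloxy)-4α-hydroxy-5β-H-daucane-6,10-dione (C8 epimers), via cyclobutane-1,2-diol 8 (not isolated)
Conditions: K2CO3 (cat.), MeOH, 0 °C; concentrate; Pb(OAc)4, CH2Cl2, −20 → 0 °C
Reagents that add atoms: none
Why: Methanolysis frees the cis-ditertiary cyclobutane-1,2-diol 8, which forms a cyclic Pb(IV) diester that fragments in a concerted two-electron process (Criegee glycol cleavage), breaking the C6–C10 bond. Because this bond is shared by the four-membered ring (C1, C5, C6, C10) and the auxiliary five-membered ring (C6–C10), its scission merges both into the seven-membered ring C1, C5–C10 with ketones at C6 and C10, driven by release of cyclobutane strain. The closest known reaction type is the two-carbon ring enlargement by enone–alkene photocycloaddition followed by 1,2-diol cleavage (or de Mayo retro-aldol) to bicyclo[5.3.0]decanediones. The ring is not closed by bond formation, so no Baldwin mode applies: it arises by fragmentative enlargement of the cyclobutane. No new stereocentre is formed; C1 and C5 (cis, from step 4), C2 and C4 pass unchanged, while the C6/C10 centres are erased so that all photoadduct isomers converge on 9. The step needs chemoselective cleavage of the only vicinal diol without epimerisation of H-5 (now α to the C6 ketone) or retro-aldol loss of the C4 carbinol; the isolated tertiary 4-OH, the silyl ether at O2 and the cold, non-basic Pb(OAc)4 conditions should secure this.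

Step 7
Reactants: 9 2β-(tert-butyldimethylsilyloxy)-4α-hydroxy-5β-H-daucane-6,10-dione
Product: 10 2β-(tert-butyldimethylsilyloxy)-4α,6β-dihydroxy-5β-H-daucan-10-one
Conditions: Me4NBH(OAc)3, MeCN/AcOH, −30 °C
Reagents that add atoms: none
Why: Evans–Saksena reduction: ligand exchange puts boron on O4 and the hydride is delivered through a six-membered transition state; since C4–O is cis to the C5–C6 bond on the cyclopentane, boron reaches only the C6 face anti to H-5, giving the 6β-alcohol (4,6-anti diol), and the C10 ketone, which has no free β-hydroxyl (O2 is silylated), is left.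

Step 8
Reactants: 10 2β-(tert-butyldimethylsilyloxy)-4α,6β-dihydroxy-5β-H-daucan-10-one
Product: 11 2β-(tert-butyldimethylsilyloxy)-4α-hydroxy-10-oxo-5β-H-daucan-6β-yl (E)-2-methylbut-2-enoate
Conditions: tigloyl chloride, Et3N, DMAP (cat.), CH2Cl2, 0 → 23 °C
Reagents that add atoms: tigloyl chloride, C/C=C(\C)C(=O)Cl
Why: DMAP-catalysed acylation of the only secondary alcohol (6β-OH); the tertiary 4-OH does not react under these conditions and the (E)-acid chloride transfers the tigloyl group without isomerisation.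

Step 9
Reactants: 11 2β-(tert-butyldimethylsilyloxy)-4α-hydroxy-10-oxo-5β-H-daucan-6β-yl (E)-2-methylbut-2-enoate
Product: 12 2β-(tert-butyldimethylsilyloxy)-4α,10-bis(trimethylsilyloxy)-5β-H-dauc-9-en-6β-yl (E)-2-methylbut-2-enoate
Conditions: TMSOTf, Et3N, CH2Cl2, −78 → 0 °C
Reagents that add atoms: trimethylsilyl trifluoromethanesulfonate, C[Si](C)(C)OS(=O)(=O)C(F)(F)F
Why: Soft enolisation/silylation: the C10 ketone can enolise only towards C9 because C1 is quaternary, so a single silyl enol ether forms, and the tertiary 4-OH is capped as its TMS ether at the same time.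

Step 10
Reactants: 12 2β-(tert-butyldimethylsilyloxy)-4α,10-bis(trimethylsilyloxy)-5β-H-dauc-9-en-6β-yl (E)-2-methylbut-2-enoate
Product: 13 2β-(tert-butyldimethylsilyloxy)-4α-(trimethylsilyloxy)-10-oxo-5β-H-dauc-8-en-6β-yl (E)-2-methylbut-2-enoate
Conditions: Pd(OAc)2 (1.1 equiv), MeCN, 23–40 °C
Reagents that add atoms: none
Why: Saegusa–Ito oxidation: the Pd(II) enolate at C9 undergoes β-hydride elimination of the only β-hydrogen (H-8) to give the C8=C9 enone, which makes C8 sp2 and so merges both C8 epimers.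

Step 11
Reactants: 13 2β-(tert-butyldimethylsilyloxy)-4α-(trimethylsilyloxy)-10-oxo-5β-H-dauc-8-en-6β-yl (E)-2-methylbut-2-enoate
Product: 14 2β-(tert-butyldimethylsilyloxy)-10α-hydroxy-4α-(trimethylsilyloxy)-5β-H-dauc-8-en-6β-yl (E)-2-methylbut-2-enoate
Conditions: NaBH4, CeCl3·7H2O, MeOH, −78 °C
Reagents that add atoms: none
Why: Luche 1,2-reduction of the enone: hydride should enter C10 from the convex β-face, anti to the pseudoaxial C1–C2 bond of the cis-fused cyclopentane (the angular methyl lies pseudoequatorial), giving the 10α-allylic alcohol; esters and silyl ethers are inert at −78 °C.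

Step 12
Reactants: 14 2β-(tert-butyldimethylsilyloxy)-10α-hydroxy-4α-(trimethylsilyloxy)-5β-H-dauc-8-en-6β-yl (E)-2-methylbut-2-enoate
Product: 15 8α,9α-epoxy-2β-(tert-butyldimethylsilyloxy)-10α-hydroxy-4α-(trimethylsilyloxy)-5β-H-daucan-6β-yl (E)-2-methylbut-2-enoate
Conditions: VO(acac)2 (5 mol %), t-BuOOH, CH2Cl2, 0 → 23 °C
Reagents that add atoms: tert-butyl hydroperoxide, CC(C)(C)OO
Why: Vanadium-catalysed hydroxyl-directed epoxidation: the 10α-vanadate delivers the peroxide oxygen to the syn face of the trisubstituted C8=C9 alkene, setting C8 and C9 as the 8α,9α-epoxide; the electron-poor tiglate alkene does not react.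

Step 13
Reactants: 15 8α,9α-epoxy-2β-(tert-butyldimethylsilyloxy)-10α-hydroxy-4α-(trimethylsilyloxy)-5β-H-daucan-6β-yl (E)-2-methylbut-2-enoate
Product: 16 8α,9α-epoxy-2β-(tert-butyldimethylsilyloxy)-4α-(trimethylsilyloxy)-5β-H-daucane-6β,10α-diyl bis[(E)-2-methylbut-2-enoate]
Conditions: tiglic acid, 2,4,6-trichlorobenzoyl chloride, Et3N, toluene, 23 °C; then 15, DMAP, 60 °C
Reagents that add atoms: tiglic acid, C/C=C(\C)C(=O)O
Why: Yamaguchi esterification via the mixed anhydride and the acyl-DMAP cation acylates the hindered neopentylic 10α-OH; the cis-epoxy alcohol cannot undergo Payne rearrangement (O10 is syn to the epoxide), the tertiary silyl ether at O4 is inert, and the (E)-geometry of the tiglate is the stable one.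

Step 14
Reactants: 16 8α,9α-epoxy-2β-(tert-butyldimethylsilyloxy)-4α-(trimethylsilyloxy)-5β-H-daucane-6β,10α-diyl bis[(E)-2-methylbut-2-enoate]
Product: 17 8α,9α-epoxy-2β,4α-dihydroxy-5β-H-daucane-6β,10α-diyl bis[(E)-2-methylbut-2-enoate] (target)
Conditions: TBAF, AcOH, THF, 23 → 40 °C
Reagents that add atoms: none
Why: Fluoride-induced Si–O cleavage removes the TBS group at O2 and the TMS group at O4; acetic acid buffers the alkoxides so that neither acyl migration nor epoxide opening should intervene, and the product is target 17.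

**Compound list**
1 | dimethyl 3-methylpentanedioate | COC(=O)CC(C)CC(=O)OC | starting material
2 | 4-methyl-1,2-bis(trimethylsilyloxy)cyclopent-1-ene | CC1CC(O[Si](C)(C)C)=C(O[Si](C)(C)C)C1 | intermediate
3 | (S)-4-(tert-butyldimethylsilyloxy)cyclopent-2-en-1-one | O=C1C=C[C@@H](O[Si](C)(C)C(C)(C)C)C1 | starting material
4 | (3S,4S)-4-(tert-butyldimethylsilyloxy)-3-methyl-1-(trimethylsilyloxy)cyclopent-1-ene (methyl trans to OTBS) | C[C@H]1C=C(O[Si](C)(C)C)C[C@@H]1O[Si](C)(C)C(C)(C)C | intermediate
5 | (S)-4-(tert-butyldimethylsilyloxy)-3-methylcyclopent-2-en-1-one | CC1=CC(=O)C[C@@H]1O[Si](C)(C)C(C)(C)C | intermediate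
6 | cis-anti-cis 5-(tert-butyldimethylsilyloxy)-6,9-dimethyl-1,7-bis(trimethylsilyloxy)tricyclo[5.3.0.0^{2,6}]decan-3-one (daucane atoms: C4 ketone; 2β-OTBS; 1β-CH3; 5β-H; cyclobutane bonds C1–C10 and C5–C6 on the α-face; C8 epimers) | C[Si](C)(C)O[C@@]13CC(C)C[C@@]3(O[Si](C)(C)C)[C@@]2(C)[C@@H]1C(=O)C[C@@H]2O[Si](C)(C)C(C)(C)C | intermediate
7 | 5-(tert-butyldimethylsilyloxy)-3-isopropyl-6,9-dimethyl-1,7-bis(trimethylsilyloxy)tricyclo[5.3.0.0^{2,6}]decan-3-ol (4β-isopropyl; 4α-OH; C8 epimers) | C[Si](C)(C)O[C@@]13CC(C)C[C@@]3(O[Si](C)(C)C)[C@@]2(C)[C@@H]1[C@](O)(C(C)C)C[C@@H]2O[Si](C)(C)C(C)(C)C | intermediate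
8 | 5-(tert-butyldimethylsilyloxy)-3-isopropyl-6,9-dimethyltricyclo[5.3.0.0^{2,6}]decane-1,3,7-triol (cis-cyclobutane-1,2-diol; not isolated) | O[C@@]13CC(C)C[C@@]3(O)[C@@]2(C)[C@@H]1[C@](O)(C(C)C)C[C@@H]2O[Si](C)(C)C(C)(C)C | intermediate
9 | 2β-(tert-butyldimethylsilyloxy)-4α-hydroxy-5β-H-daucane-6,10-dione (C8 epimers) | O=C1CC(C)CC(=O)[C@@]2(C)[C@@H]1[C@](O)(C(C)C)C[C@@H]2O[Si](C)(C)C(C)(C)C | intermediate
10 | 2β-(tert-butyldimethylsilyloxy)-4α,6β-dihydroxy-5β-H-daucan-10-one (C8 epimers) | O[C@H]1CC(C)CC(=O)[C@@]2(C)[C@@H]1[C@](O)(C(C)C)C[C@@H]2O[Si](C)(C)C(C)(C)C | intermediate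
11 | 2β-(tert-butyldimethylsilyloxy)-4α-hydroxy-10-oxo-5β-H-daucan-6β-yl (E)-2-methylbut-2-enoate (C8 epimers) | C/C=C(\C)C(=O)O[C@H]1CC(C)CC(=O)[C@@]2(C)[C@@H]1[C@](O)(C(C)C)C[C@@H]2O[Si](C)(C)C(C)(C)C | intermediate
12 | 2β-(tert-butyldimethylsilyloxy)-4α,10-bis(trimethylsilyloxy)-5β-H-dauc-9-en-6β-yl (E)-2-methylbut-2-enoate (C8 epimers) | C/C=C(\C)C(=O)O[C@H]1CC(C)C=C(O[Si](C)(C)C)[C@@]2(C)[C@@H]1[C@](O[Si](C)(C)C)(C(C)C)C[C@@H]2O[Si](C)(C)C(C)(C)C | intermediate
13 | 2β-(tert-butyldimethylsilyloxy)-4α-(trimethylsilyloxy)-10-oxo-5β-H-dauc-8-en-6β-yl (E)-2-methylbut-2-enoate | C/C=C(\C)C(=O)O[C@H]1CC(C)=CC(=O)[C@@]2(C)[C@@H]1[C@](O[Si](C)(C)C)(C(C)C)C[C@@H]2O[Si](C)(C)C(C)(C)C | intermediate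
14 | 2β-(tert-butyldimethylsilyloxy)-10α-hydroxy-4α-(trimethylsilyloxy)-5β-H-dauc-8-en-6β-yl (E)-2-methylbut-2-enoate | C/C=C(\C)C(=O)O[C@H]1CC(C)=C[C@H](O)[C@@]2(C)[C@@H]1[C@](O[Si](C)(C)C)(C(C)C)C[C@@H]2O[Si](C)(C)C(C)(C)C | intermediate
15 | 8α,9α-epoxy-2β-(tert-butyldimethylsilyloxy)-10α-hydroxy-4α-(trimethylsilyloxy)-5β-H-daucan-6β-yl (E)-2-methylbut-2-enoate | C/C=C(\C)C(=O)O[C@H]1C[C@]2(C)O[C@@H]2[C@H](O)[C@@]2(C)[C@@H]1[C@](O[Si](C)(C)C)(C(C)C)C[C@@H]2O[Si](C)(C)C(C)(C)C | intermediate
16 | 8α,9α-epoxy-2β-(tert-butyldimethylsilyloxy)-4α-(trimethylsilyloxy)-5β-H-daucane-6β,10α-diyl bis[(E)-2-methylbut-2-enoate] | C/C=C(\C)C(=O)O[C@H]1C[C@]2(C)O[C@@H]2[C@H](OC(=O)/C(C)=C/C)[C@@]2(C)[C@@H]1[C@](O[Si](C)(C)C)(C(C)C)C[C@@H]2O[Si](C)(C)C(C)(C)C | intermediate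
17 | 8α,9α-epoxy-2β,4α-dihydroxy-5β-H-daucane-6β,10α-diyl bis[(E)-2-methylbut-2-enoate] (CNP0265715.1) | C/C=C(\C)C(=O)O[C@H]1C[C@]2(C)O[C@@H]2[C@H](OC(=O)/C(C)=C/C)[C@@]2(C)[C@@H]1[C@](O)(C(C)C)C[C@@H]2O | target

**Summary**
Total step count: 14. Longest linear sequence: 13 steps (3 → 17, steps 2–14); step 1 prepares the second photocomponent.

Steps most likely to fail:

Step 11 (most uncertain). Hydride delivery to the concave face of C10, or low facial discrimination, would give the 10β-alcohol, which would also steer the epoxide to the wrong face. Fallback: replace substrate control by catalyst control with a Corey–Bakshi–Shibata reduction of 13 ((R)-2-methyl-CBS-oxazaborolidine, catecholborane, toluene, −78 °C). The (R)-catalyst is the one predicted if the fully substituted C1 arm acts as the large group; the (S)-catalyst is tried if the alkenyl arm dominates. The fallback sets out from 13 and returns to the route at 14 without a new compound.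

Step 5. Enolisation of the hindered cyclobutyl ketone (followed by β-elimination of the O2 silyloxy group) or β-hydride transfer from the secondary Grignard reagent may outrun 1,2-addition. Fallback: from 6, add the smaller sp2 nucleophile 2-propenylmagnesium bromide (CeCl3, THF, −78 °C), which should give the isopropenyl carbinol F1, then hydrogenate the 1,1-disubstituted alkene (H2, Pd/C, EtOAc) to return to the route at 7.

Step 7. Ligand exchange at the hindered tertiary 4-OH may be too slow for internal delivery, so that reduction stalls or proceeds by external attack on the other face. Fallback: from 9, reduce with an external hydride (NaBH4, MeOH, −40 °C), which should attack the more accessible C6 ketone from the convex β-face to give the 6α-alcohol F2. Esterification under Mitsunobu conditions (tiglic acid, PPh3, DIAD, toluene) then inverts C6 and returns to the route directly at 11.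

**Further compounds**
F1 | step 5 | 5-(tert-butyldimethylsilyloxy)-6,9-dimethyl-3-(prop-1-en-2-yl)-1,7-bis(trimethylsilyloxy)tricyclo[5.3.0.0^{2,6}]decan-3-ol (4β-isopropenyl; 4α-OH) | C[Si](C)(C)O[C@@]13CC(C)C[C@@]3(O[Si](C)(C)C)[C@@]2(C)[C@@H]1[C@](O)(C(C)=C)C[C@@H]2O[Si](C)(C)C(C)(C)C
F2 | step 7 | 2β-(tert-butyldimethylsilyloxy)-4α,6α-dihydroxy-5β-H-daucan-10-one | O[C@@H]1CC(C)CC(=O)[C@@]2(C)[C@@H]1[C@](O)(C(C)C)C[C@@H]2O[Si](C)(C)C(C)(C)C
F0 | step 11 | none | none
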